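Ring B is opened at the bond between its acetyl-bearing carbon and the neighbouring oxygenated carbon that adjoins the CMe2 carbon. In the forward sense, one intramolecular Claisen condensation folds a linear chain: the C6 methylene, flanked by the C5 and C7 ketones, attacks the C1 methyl ester and closes the carbocycle with the complete 2-acetyl-1,3,5-trione array in place. The step exploits the quaternary CMe2 carbon of ring B, which keeps the ester non-enolisable and stops the ring at the dienone instead of a phenol. The precursor is methyl 2,2-dimethyl-3,5,7-trioxooctanoate carrying at C4 the ring A benzyl group, with both phenols masked as benzyl ethers and the ring A acetyl already present.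

Key step: step 6

Remark: chain numbering is C1 ester carbon, C2 CMe2, C3/C5/C7 carbonyls, C8 methyl; the target has no stereocentre and the enolisable C4 centre of the open-chain intermediates is racemic; the C7 carbonyl is carried as a dioxolane until the step before cyclisation, because acylating the terminal methyl after ring A is attached would need a polyanion that enolises the ring A acetyl and closes the ring prematurely without the acetyl group.

Step 1
Reactants: 1 2,6-dihydroxy-4-methoxyacetophenone
Product: 2 3-acetyl-2,4-dihydroxy-6-methoxybenzaldehyde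
Conditions: Cl2CHOMe (1.1 equiv), TiCl4 (3 equiv), CH2Cl2, −10 °C → rt; then ice-cold 1 M HCl
Reagents that add atoms: dichloromethyl methyl ether, COC(Cl)Cl (formyl carbon); water, O (formyl oxygen on hydrolytic work-up)
Why: Rieche formylation, in which the TiCl4-activated dichloromethyl methyl ether substitutes the only free and strongly activated ring position (C3, equivalent to C5, between a hydroxyl and the methoxy group), while the first formyl group deactivates the ring against a second substitution.

Step 2
Reactants: 2 3-acetyl-2,4-dihydroxy-6-methoxybenzaldehyde; 3 benzyl bromide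
Product: 4 3-acetyl-2,4-bis(benzyloxy)-6-methoxybenzaldehyde
Conditions: BnBr (2.5 equiv), K2CO3 (3 equiv), DMF, 60 °C
Reagents that add atoms: benzyl bromide (3), BrCc1ccccc1
Why: Williamson ether synthesis, in which warm K2CO3 in DMF breaks the carbonyl chelation of both phenols and the phenoxides are O-alkylated, the two acyl groups disfavouring C-benzylation of the ring.

Step 3
Reactants: 5 methyl 2,2-dimethyl-3-oxobutanoate (2.1 equiv); 6 ethyl 2-(2-methyl-1,3-dioxolan-2-yl)acetate (1.0 equiv)
Product: 7 methyl 2,2-dimethyl-6-(2-methyl-1,3-dioxolan-2-yl)-3,5-dioxohexanoate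
Conditions: LiN(i-Pr)2 (2.05 equiv), THF, −78 °C; then 6, −78 °C → rt; AcOH quench, aqueous NH4Cl work-up
Reagents that add atoms: none
Why: Crossed Claisen condensation, in which 5 can enolise only at its acetyl methyl group, the lithium enolate is acylated by the ester of 6, and the second equivalent of enolate deprotonates the new β-diketone and so protects it, while the dioxolane stores the future C7 carbonyl so that C4 is the only doubly activated methylene and the chain cannot yet cyclise.

Step 4
Reactants: 4 3-acetyl-2,4-bis(benzyloxy)-6-methoxybenzaldehyde; 7 methyl 2,2-dimethyl-6-(2-methyl-1,3-dioxolan-2-yl)-3,5-dioxohexanoate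
Product: 9 methyl 4-{[3-acetyl-2,4-bis(benzyloxy)-6-methoxyphenyl]methyl}-2,2-dimethyl-6-(2-methyl-1,3-dioxolan-2-yl)-3,5-dioxohexanoate (racemic at C4), via alkylidene diketone 8 (not isolated)
Conditions: proline (0.2 equiv), Hantzsch ester (diethyl 2,6-dimethyl-1,4-dihydropyridine-3,5-dicarboxylate, 1.2 equiv), EtOH, 40 °C
Reagents that add atoms: none
Why: Three-component reductive alkylation (amine-catalysed Knoevenagel condensation followed by transfer hydrogenation), in which condensation is possible only at the C4 methylene between two ketones and the electron-poor alkylidene diketone 8 takes hydride from the Hantzsch ester, giving mono-C-benzylation without base and leaving the hindered ring A acetyl untouched; the new C4 centre is formed racemic.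

Step 5
Reactants: 9 methyl 4-{[3-acetyl-2,4-bis(benzyloxy)-6-methoxyphenyl]methyl}-2,2-dimethyl-6-(2-methyl-1,3-dioxolan-2-yl)-3,5-dioxohexanoate
Product: 10 methyl 4-{[3-acetyl-2,4-bis(benzyloxy)-6-methoxyphenyl]methyl}-2,2-dimethyl-3,5,7-trioxooctanoate (racemic at C4, keto–enol mixture)
Conditions: 2 M aq HCl/THF (1:4), 0 °C → rt, stopped at full conversion
Reagents that add atoms: water, O
Why: Acid-catalysed ketal hydrolysis, in which dilute aqueous acid cleaves the β-keto dioxolane while the benzyl ethers, the hindered methyl ester and the diketone survive, and the large excess of water favours hydrolysis over cyclodehydration to a pyranone.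

Step 6
Reactants: 10 methyl 4-{[3-acetyl-2,4-bis(benzyloxy)-6-methoxyphenyl]methyl}-2,2-dimethyl-3,5,7-trioxooctanoate
Product: 11 2-acetyl-6-{[3-acetyl-2,4-bis(benzyloxy)-6-methoxyphenyl]methyl}-3,5-dihydroxy-4,4-dimethylcyclohexa-2,5-dien-1-one
Conditions: NaH (2.2 equiv), THF, 0 °C → 40 °C; then 1 M HCl, 0 °C
Reagents that add atoms: none
Why: NaH removes the most acidic proton, on the C6 methylene between the C5 and C7 ketones, and the stabilised enolate adds through carbon to the C1 methyl ester; the tetrahedral intermediate expels methoxide, which is consumed at once by deprotonating the new, strongly acidic 2-acyl-1,3,5-trione, so the closure is pulled to completion. This is the intramolecular Claisen (Dieckmann-type) cyclisation by which 3,5,7-trioxoalkanoates are turned into acylphloroglucinols, here arrested at the 4,4-dimethyl dienone because C2 bears no hydrogen. Ring B closes in the 6-exo-trig mode, the ester carbonyl oxygen lying outside the new six-membered carbocycle. No stereocentre is created, and the labile C4 centre of the chain becomes an sp2 ring carbon. The step needs C- over O-acylation and reaction at C6 alone: carbanions at C4 or C8 could only close four- or eight-membered rings, an enol lactone formed through oxygen reopens while the doubly deprotonated C-acyl trione is where the equilibria drain, and the gem-dimethyl group both forbids enolisation of the ester and compresses the chain into the reactive rotamer. A hydride base in an aprotic solvent keeps free alkoxide low and so limits retro-Claisen scission at the C3 carbonyl, and the benzyl ethers keep the ring A oxygens out of the reaction.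

Step 7
Reactants: 11 2-acetyl-6-{[3-acetyl-2,4-bis(benzyloxy)-6-methoxyphenyl]methyl}-3,5-dihydroxy-4,4-dimethylcyclohexa-2,5-dien-1-one
Product: 12 2-acetyl-6-[(3-acetyl-2,4-dihydroxy-6-methoxyphenyl)methyl]-3,5-dihydroxy-4,4-dimethylcyclohexa-2,5-dien-1-one (target)
Conditions: H2 (1 atm), 10% Pd/C, EtOAc/MeOH, rt
Reagents that add atoms: none
Why: Catalytic hydrogenolysis of the two aryl benzyl ethers under neutral conditions, which should spare the chelated aryl ketone and the fully substituted, hydrogen-bonded enone units of ring B and frees the ring A phenols only at the very end.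

Compound list
1 | 2,6-dihydroxy-4-methoxyacetophenone | COc1cc(O)c(C(C)=O)c(O)c1 | starting material
2 | 3-acetyl-2,4-dihydroxy-6-methoxybenzaldehyde | COc1cc(O)c(C(C)=O)c(O)c1C=O | intermediate
3 | benzyl bromide | BrCc1ccccc1 | starting material
4 | 3-acetyl-2,4-bis(benzyloxy)-6-methoxybenzaldehyde | COc1cc(OCc2ccccc2)c(C(C)=O)c(OCc2ccccc2)c1C=O | intermediate
5 | methyl 2,2-dimethyl-3-oxobutanoate | CC(=O)C(C)(C)C(=O)OC | starting material
6 | ethyl 2-(2-methyl-1,3-dioxolan-2-yl)acetate | CCOC(=O)CC1(C)OCCO1 | starting material
7 | methyl 2,2-dimethyl-6-(2-methyl-1,3-dioxolan-2-yl)-3,5-dioxohexanoate | COC(=O)C(C)(C)C(=O)CC(=O)CC1(C)OCCO1 | intermediate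
8 | methyl 4-{[3-acetyl-2,4-bis(benzyloxy)-6-methoxyphenyl]methylidene}-2,2-dimethyl-6-(2-methyl-1,3-dioxolan-2-yl)-3,5-dioxohexanoate (not isolated; alkene geometry uncontrolled and removed on reduction) | COC(=O)C(C)(C)C(=O)C(=Cc1c(OC)cc(OCc2ccccc2)c(C(C)=O)c1OCc1ccccc1)C(=O)CC1(C)OCCO1 | intermediate
9 | methyl 4-{[3-acetyl-2,4-bis(benzyloxy)-6-methoxyphenyl]methyl}-2,2-dimethyl-6-(2-methyl-1,3-dioxolan-2-yl)-3,5-dioxohexanoate (racemic at C4) | COC(=O)C(C)(C)C(=O)C(Cc1c(OC)cc(OCc2ccccc2)c(C(C)=O)c1OCc1ccccc1)C(=O)CC1(C)OCCO1 | intermediate
10 | methyl 4-{[3-acetyl-2,4-bis(benzyloxy)-6-methoxyphenyl]methyl}-2,2-dimethyl-3,5,7-trioxooctanoate (racemic at C4) | COC(=O)C(C)(C)C(=O)C(Cc1c(OC)cc(OCc2ccccc2)c(C(C)=O)c1OCc1ccccc1)C(=O)CC(C)=O | intermediate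
11 | 2-acetyl-6-{[3-acetyl-2,4-bis(benzyloxy)-6-methoxyphenyl]methyl}-3,5-dihydroxy-4,4-dimethylcyclohexa-2,5-dien-1-one | COc1cc(OCc2ccccc2)c(C(C)=O)c(OCc2ccccc2)c1CC1=C(O)C(C)(C)C(O)=C(C(C)=O)C1=O | intermediate
12 | 2-acetyl-6-[(3-acetyl-2,4-dihydroxy-6-methoxyphenyl)methyl]-3,5-dihydroxy-4,4-dimethylcyclohexa-2,5-dien-1-one (achiral) | COc1cc(O)c(C(C)=O)c(O)c1CC1=C(O)C(C)(C)C(O)=C(C(C)=O)C1=O | target

Total step count: 7
Longest linear sequence: 6 steps (steps 1, 2, 4, 5, 6, 7, from 1 to 12); step 3 is a one-step side branch.

Steps most likely to fail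

Step 6 (key step). Attack through oxygen instead of carbon, retro-Claisen scission at the C3 carbonyl next to the quaternary carbon, or sluggish addition to the hindered α-quaternary ester could each divert the closure. Fallback: ring B is brought in already closed. Setting out from aldehyde 4, the known 2-acetyl-3,5-dihydroxy-4,4-dimethylcyclohexa-2,5-dien-1-one (acetylfilicinic acid) F1, obtainable from commercial 2,4,6-trihydroxyacetophenone by geminal C-methylation (MeI, NaOMe, MeOH), would be joined to 4 at its single free ring CH by proline/Hantzsch ester reductive alkylation. This comes back to the route at 11.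

Step 4. Knoevenagel condensation of a doubly ortho-substituted, electron-rich aldehyde with an acyclic diketone that is hindered on one side may be slow, so the sequence could stall before hydride transfer. Fallback: alkylation instead of condensation–reduction. Setting out from 4, NaBH4 (MeOH, 0 °C) should reduce only the aldehyde to 1-[2,6-bis(benzyloxy)-3-(hydroxymethyl)-4-methoxyphenyl]ethan-1-one F2. SOCl2 with pyridine in CH2Cl2 at 0 °C would convert it into 1-[2,6-bis(benzyloxy)-3-(chloromethyl)-4-methoxyphenyl]ethan-1-one F3, used crude at once. C-Alkylation of the potassium enolate of 7 (K2CO3, acetone) with this chloride comes back to the route at 9.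

Step 3. Proton transfer from the enolisable ketal ester to the ketone enolate, followed by β-elimination that opens the dioxolane, and slow acyl transfer from a simple ester to a lithium enolate could erode the condensation. Fallback: an activated acyl donor under soft enolisation. Setting out from 6, saponification (LiOH, THF/H2O, acidification only to pH 4) would give 2-(2-methyl-1,3-dioxolan-2-yl)acetic acid F4. Coupling with 1H-benzotriazole (N,N'-dicyclohexylcarbodiimide, CH2Cl2) would give 1-(1H-benzotriazol-1-yl)-2-(2-methyl-1,3-dioxolan-2-yl)ethan-1-one F5. This acylates 5 at its acetyl methyl group under MgBr2·OEt2/i-Pr2NEt in CH2Cl2 at rt, without any strong base, and comes back to the route at 7.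

Further compounds
F1 | step 6 | 2-acetyl-3,5-dihydroxy-4,4-dimethylcyclohexa-2,5-dien-1-one (acetylfilicinic acid) | CC(=O)C1=C(O)C(C)(C)C(O)=CC1=O
F2 | step 4 | 1-[2,6-bis(benzyloxy)-3-(hydroxymethyl)-4-methoxyphenyl]ethan-1-one | COc1cc(OCc2ccccc2)c(C(C)=O)c(OCc2ccccc2)c1CO
F3 | step 4 | 1-[2,6-bis(benzyloxy)-3-(chloromethyl)-4-methoxyphenyl]ethan-1-one | COc1cc(OCc2ccccc2)c(C(C)=O)c(OCc2ccccc2)c1CCl
F4 | step 3 | 2-(2-methyl-1,3-dioxolan-2-yl)acetic acid | CC1(CC(=O)O)OCCO1
F5 | step 3 | 1-(1H-benzotriazol-1-yl)-2-(2-methyl-1,3-dioxolan-2-yl)ethan-1-one | CC1(CC(=O)n2nnc3ccccc32)OCCO1
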